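**Retrosynthetic overview**
- The last step is global hydrogenolysis of a tetra-O-benzyl precursor, which frees the four phenols and leaves the 7-OMe in place.
- The C2–aryl bond of the flavanone unit, and the only stereocentre, come from a rhodium-catalysed enantioselective 1,4-addition of an arylboronic acid (carrying the whole benzylated flavone–diaryl ether) to 5-(benzyloxy)-7-methoxychromone.
- The boronic acid comes from the aryl bromide. The flavone pyranone ring comes from a 2'-hydroxychalcone by iodine/DMSO oxidative cyclisation, and the chalcone from a Claisen–Schmidt condensation.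
- The diaryl ether C–O bond is made first, by Chan–Lam coupling of 4-(benzyloxy)-3-hydroxybenzaldehyde with 4-bromophenylboronic acid.
- Ring order: diaryl ether, then the flavone pyranone ring, then the chromanone ring of the flavanone unit (bought as a chromone and saturated last by the conjugate addition).

Assumption: the (S)-ligand in step 7 is chosen by analogy with 2-cyclohexenone, where (S)-biaryl bisphosphine rhodium catalysts give the corresponding face selectivity; if a first run gives the (2R)-product, the (R)-ligand is used with nothing else changed.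

**Route**

Step 1
Reactants: 1 5,7-dihydroxy-4H-chromen-4-one
Product: 2 5-hydroxy-7-methoxy-4H-chromen-4-one
Conditions: MeI (1.1 equiv), K2CO3 (1.1 equiv), acetone, 45 °C
Reagents that add atoms: iodomethane, CI
Why: Williamson etherification in which the free, more acidic 7-OH is alkylated while the 5-OH, hydrogen-bonded to the C4 carbonyl, stays untouched with one equivalent of MeI.

Step 2
Reactants: 2 5-hydroxy-7-methoxy-4H-chromen-4-one
Product: 3 5-(benzyloxy)-7-methoxy-4H-chromen-4-one
Conditions: BnBr (1.5 equiv), K2CO3 (2 equiv), DMF, 60 °C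
Reagents that add atoms: benzyl bromide, BrCc1ccccc1
Why: Williamson O-benzylation of the chelated phenol under more forcing conditions masks the acetylacetonate-like 5-hydroxy-4-keto chelate that would otherwise bind rhodium in step 7.

Step 3
Reactants: 4 4-(benzyloxy)-3-hydroxybenzaldehyde; 5 (4-bromophenyl)boronic acid (2 equiv)
Product: 6 4-(benzyloxy)-3-(4-bromophenoxy)benzaldehyde
Conditions: Cu(OAc)2 (20 mol %), pyridine (3 equiv), 4 Å MS, CH2Cl2, O2 balloon, rt
Reagents that add atoms: none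
Why: Chan–Lam oxidative C–O coupling forms the diaryl ether at room temperature, and neither the aldehyde nor the aryl bromide reacts with copper under these conditions.

Step 4
Reactants: 6 4-(benzyloxy)-3-(4-bromophenoxy)benzaldehyde; 7 1-[2,4-bis(benzyloxy)-6-hydroxyphenyl]ethan-1-one
Product: 9 (E)-1-[2,4-bis(benzyloxy)-6-hydroxyphenyl]-3-[4-(benzyloxy)-3-(4-bromophenoxy)phenyl]prop-2-en-1-one, via aldol adduct 8 (not isolated)
Conditions: KOH (50% aq., excess), EtOH/THF, rt, 24–48 h
Reagents that add atoms: none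
Why: Claisen–Schmidt condensation, in which the aldehyde cannot enolise and the aldol adduct dehydrates by E1cB to the conjugated E-chalcone.

Step 5
Reactants: 9 (E)-1-[2,4-bis(benzyloxy)-6-hydroxyphenyl]-3-[4-(benzyloxy)-3-(4-bromophenoxy)phenyl]prop-2-en-1-one
Product: 11 5,7-bis(benzyloxy)-2-[4-(benzyloxy)-3-(4-bromophenoxy)phenyl]-4H-chromen-4-one, via 3-iodoflavanone 10 (not isolated)
Conditions: I2 (10 mol %), DMSO, 130 °C, 2–4 h
Reagents that add atoms: none
Why: Iodine-catalysed oxidative cyclisation of a 2'-hydroxychalcone (oxa-Michael closure, C3 iodination, loss of HI), with DMSO reoxidising HI to I2; keeping iodine catalytic protects the benzyl ethers.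

Step 6
Reactants: 11 5,7-bis(benzyloxy)-2-[4-(benzyloxy)-3-(4-bromophenoxy)phenyl]-4H-chromen-4-one
Product: 12 {4-[2-(benzyloxy)-5-[5,7-bis(benzyloxy)-4-oxo-4H-chromen-2-yl]phenoxy]phenyl}boronic acid
Conditions: B2(OH)4 (3 equiv), PdCl(XPhos)(2'-aminobiphenyl-2-yl) (2 mol %), XPhos (4 mol %), KOAc (3 equiv), EtOH/THF 1:1, 70 °C; aqueous work-up
Reagents that add atoms: tetrahydroxydiboron, OB(O)B(O)O
Why: Miyaura-type palladium-catalysed borylation of the aryl bromide with tetrahydroxydiboron gives the free boronic acid directly, under acetate conditions that the flavone and benzyl ethers tolerate.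

Step 7
Reactants: 3 5-(benzyloxy)-7-methoxy-4H-chromen-4-one (1.0 equiv); 12 {4-[2-(benzyloxy)-5-[5,7-bis(benzyloxy)-4-oxo-4H-chromen-2-yl]phenoxy]phenyl}boronic acid (1.3 equiv)
Product: 13 (2S)-5-(benzyloxy)-2-{4-[2-(benzyloxy)-5-[5,7-bis(benzyloxy)-4-oxo-4H-chromen-2-yl]phenoxy]phenyl}-7-methoxy-2,3-dihydro-4H-chromen-4-one
Conditions: [Rh(OH)(cod)]2 (2.5 mol %), (S)-6,6'-dimethoxy-2,2'-bis[bis(3,4,5-trifluorophenyl)phosphino]biphenyl (5.5 mol %), CH2Cl2/H2O 10:1, 25 °C
Reagents that add atoms: none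
Why: Hayashi–Miyaura rhodium-catalysed asymmetric 1,4-addition, in which the aryl–rhodium formed by transmetalation adds to the Re face of C2 of the chromone under control of the electron-poor (S)-bisphosphine and water protonates the rhodium enolate to give the (2S)-flavanone; the 2-aryl-substituted flavone in 12 is too hindered an acceptor to compete.

Step 8
Reactants: 13 (2S)-5-(benzyloxy)-2-{4-[2-(benzyloxy)-5-[5,7-bis(benzyloxy)-4-oxo-4H-chromen-2-yl]phenoxy]phenyl}-7-methoxy-2,3-dihydro-4H-chromen-4-one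
Product: 14 (2S)-5-hydroxy-2-{4-[5-(5,7-dihydroxy-4-oxo-4H-chromen-2-yl)-2-hydroxyphenoxy]phenyl}-7-methoxy-2,3-dihydro-4H-chromen-4-one (CNP0161794.1)
Conditions: H2 (1 atm), 10% Pd/C, THF/MeOH 1:1, rt, stopped after uptake of 4 equiv H2
Reagents that add atoms: none
Why: Catalytic hydrogenolysis cleaves the four benzyl ethers faster than it touches the flavone C2=C3 bond, the aryl ketones or the cyclic benzylic C2–O bond, and the neutral medium cannot open the flavanone ring, so C2 stays (S).

**Compound list**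

1 | 5,7-dihydroxy-4H-chromen-4-one | O=c1ccoc2cc(O)cc(O)c12 | starting material
2 | 5-hydroxy-7-methoxy-4H-chromen-4-one | COc1cc(O)c2c(=O)ccoc2c1 | intermediate
3 | 5-(benzyloxy)-7-methoxy-4H-chromen-4-one | COc1cc(OCc2ccccc2)c2c(=O)ccoc2c1 | intermediate
4 | 4-(benzyloxy)-3-hydroxybenzaldehyde | O=Cc1ccc(OCc2ccccc2)c(O)c1 | starting material
5 | (4-bromophenyl)boronic acid | OB(O)c1ccc(Br)cc1 | starting material
6 | 4-(benzyloxy)-3-(4-bromophenoxy)benzaldehyde | O=Cc1ccc(OCc2ccccc2)c(Oc2ccc(Br)cc2)c1 | intermediate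
7 | 1-[2,4-bis(benzyloxy)-6-hydroxyphenyl]ethan-1-one | CC(=O)c1c(O)cc(OCc2ccccc2)cc1OCc1ccccc1 | starting material
8 | 1-[2,4-bis(benzyloxy)-6-hydroxyphenyl]-3-[4-(benzyloxy)-3-(4-bromophenoxy)phenyl]-3-hydroxypropan-1-one (racemic aldol adduct, not isolated) | OC(CC(=O)c1c(O)cc(OCc2ccccc2)cc1OCc1ccccc1)c1ccc(OCc2ccccc2)c(Oc2ccc(Br)cc2)c1 | intermediate
9 | (E)-1-[2,4-bis(benzyloxy)-6-hydroxyphenyl]-3-[4-(benzyloxy)-3-(4-bromophenoxy)phenyl]prop-2-en-1-one | O=C(/C=C/c1ccc(OCc2ccccc2)c(Oc2ccc(Br)cc2)c1)c1c(O)cc(OCc2ccccc2)cc1OCc1ccccc1 | intermediate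
10 | 5,7-bis(benzyloxy)-2-[4-(benzyloxy)-3-(4-bromophenoxy)phenyl]-3-iodo-2,3-dihydro-4H-chromen-4-one (racemic, not isolated) | O=C1C(I)C(c2ccc(OCc3ccccc3)c(Oc3ccc(Br)cc3)c2)Oc2cc(OCc3ccccc3)cc(OCc3ccccc3)c21 | intermediate
11 | 5,7-bis(benzyloxy)-2-[4-(benzyloxy)-3-(4-bromophenoxy)phenyl]-4H-chromen-4-one | O=c1cc(-c2ccc(OCc3ccccc3)c(Oc3ccc(Br)cc3)c2)oc2cc(OCc3ccccc3)cc(OCc3ccccc3)c12 | intermediate
12 | {4-[2-(benzyloxy)-5-[5,7-bis(benzyloxy)-4-oxo-4H-chromen-2-yl]phenoxy]phenyl}boronic acid | OB(O)c1ccc(Oc2cc(-c3cc(=O)c4c(OCc5ccccc5)cc(OCc5ccccc5)cc4o3)ccc2OCc2ccccc2)cc1 | intermediate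
13 | (2S)-5-(benzyloxy)-2-{4-[2-(benzyloxy)-5-[5,7-bis(benzyloxy)-4-oxo-4H-chromen-2-yl]phenoxy]phenyl}-7-methoxy-2,3-dihydro-4H-chromen-4-one | COc1cc(OCc3ccccc3)c2c(c1)O[C@H](c1ccc(Oc3cc(-c4cc(=O)c5c(OCc6ccccc6)cc(OCc6ccccc6)cc5o4)ccc3OCc3ccccc3)cc1)CC2=O | intermediate
14 | (2S)-5-hydroxy-2-{4-[5-(5,7-dihydroxy-4-oxo-4H-chromen-2-yl)-2-hydroxyphenoxy]phenyl}-7-methoxy-2,3-dihydro-4H-chromen-4-one | COc1cc(O)c2c(c1)O[C@H](c1ccc(Oc3cc(-c4cc(=O)c5c(O)cc(O)cc5o4)ccc3O)cc1)CC2=O | target

**Step count**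
Total: 8 steps. Longest linear sequence: 6 steps (steps 3–8, from compound 4); steps 1–2 form the short chromone branch that joins at step 7.

**Three steps most likely to fail, with fallbacks**

Step 7 (asymmetric 1,4-addition). The risks are slow addition to the electron-rich 5,7-dialkoxychromone, protodeboronation of 12, and insufficient ee. The fallback sets the stereocentre by resolution instead of catalysis. It sets out from 3 and 12, which are coupled with an achiral cationic palladium catalyst, Pd(OCOCF3)2/2,2'-bipyridine in ClCH2CH2Cl/H2O at 60 °C. This gives racemic 5-(benzyloxy)-2-{4-[2-(benzyloxy)-5-[5,7-bis(benzyloxy)-4-oxo-4H-chromen-2-yl]phenoxy]phenyl}-7-methoxy-2,3-dihydro-4H-chromen-4-one F1. The racemate is separated by preparative chiral SFC on an amylose tris(3,5-dimethylphenylcarbamate) phase. The (2S)-enantiomer is compound 13, where the route is rejoined; the (2R)-tetrabenzyl flavanone–flavone F2 is set aside.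

Step 6 (direct borylation to the free boronic acid). The risks are hydrodebromination and difficult purification of a lipophilic free boronic acid. The fallback goes through a chromatographable boronate. It sets out from 11, which undergoes Miyaura borylation with bis(pinacolato)diboron, PdCl2(dppf) and KOAc in 1,4-dioxane at 90 °C. This gives 5,7-bis(benzyloxy)-2-{4-(benzyloxy)-3-[4-(4,4,5,5-tetramethyl-1,3,2-dioxaborolan-2-yl)phenoxy]phenyl}-4H-chromen-4-one F3, which is purified on silica. The pinacol is then removed oxidatively with NaIO4/NH4OAc in acetone/H2O at rt, which returns boronic acid 12.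

Step 8 (global hydrogenolysis). The risks are over-reduction of the flavone C2=C3 bond, hydrogenolysis of the flavanone C2–O bond to a dihydrochalcone, and incomplete removal of the two chelated 5-O-benzyl groups. The fallback replaces reduction by Lewis-acid debenzylation with a cation scavenger. It sets out from 13, which is treated with BCl3 (8 equiv) and pentamethylbenzene (12 equiv) in CH2Cl2 at −78 °C and quenched with MeOH, and it arrives directly at 14. At this temperature the non-chelated 7-OMe is not cleaved. No new isolated compound is involved.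

**Further compounds**

F1 | step 7 | racemic 5-(benzyloxy)-2-{4-[2-(benzyloxy)-5-[5,7-bis(benzyloxy)-4-oxo-4H-chromen-2-yl]phenoxy]phenyl}-7-methoxy-2,3-dihydro-4H-chromen-4-one | COc1cc(OCc3ccccc3)c2c(c1)OC(c1ccc(Oc3cc(-c4cc(=O)c5c(OCc6ccccc6)cc(OCc6ccccc6)cc5o4)ccc3OCc3ccccc3)cc1)CC2=O
F2 | step 7 | (2R)-5-(benzyloxy)-2-{4-[2-(benzyloxy)-5-[5,7-bis(benzyloxy)-4-oxo-4H-chromen-2-yl]phenoxy]phenyl}-7-methoxy-2,3-dihydro-4H-chromen-4-one | COc1cc(OCc3ccccc3)c2c(c1)O[C@@H](c1ccc(Oc3cc(-c4cc(=O)c5c(OCc6ccccc6)cc(OCc6ccccc6)cc5o4)ccc3OCc3ccccc3)cc1)CC2=O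
F3 | step 6 | 5,7-bis(benzyloxy)-2-{4-(benzyloxy)-3-[4-(4,4,5,5-tetramethyl-1,3,2-dioxaborolan-2-yl)phenoxy]phenyl}-4H-chromen-4-one | CC1(C)OB(c2ccc(Oc3cc(-c4cc(=O)c5c(OCc6ccccc6)cc(OCc6ccccc6)cc5o4)ccc3OCc3ccccc3)cc2)OC1(C)C
F0 | step 8 | none | none
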